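**Strategy.** The target is the E-configured self-aldol condensation dimer of one aldehyde, the N-Boc derivative of 12-[(2R,5S,6S)-5-hydroxy-6-methylpiperidin-2-yl]dodecanal, so only one piperidine has to be built. Its ring (N1, C2 with methyl, C3 with hydroxyl, C4, C5, C6 with the chain) is disconnected into the 2-azadiene C2=N1–C6=C5, held in a 3-methyl-5-alkyl-1,2,4-triazine, and the oxygenated two-carbon unit C3–C4, an enamine of benzyloxyacetaldehyde. One inverse-electron-demand Diels–Alder reaction joins C2–C3 and C4–C5, then expels dinitrogen and pyrrolidine to give the 3-oxygenated pyridine. All-cis hydrogenation sets the three stereocentres, and salt resolution gives the single enantiomer.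

Key step: step 4

Assumption: the hydrogenation of step 5 gives a racemate, so the absolute configuration is introduced by resolution in step 6; racemates are written as both enantiomers joined by a dot.

**Step 1**
Reactants: 1 12-bromododecan-1-ol; 2 benzyl 2,2,2-trichloroacetimidate
Product: 3 benzyl 12-bromododecyl ether
Conditions: TfOH (0.05 equiv), CH2Cl2/cyclohexane, 0 °C to rt
Reagents that add atoms: benzyl 2,2,2-trichloroacetimidate, ClC(Cl)(Cl)C(=N)OCc1ccccc1
Why: Acid-catalysed O-benzylation with a trichloroacetimidate needs no alkoxide and so should spare the primary bromide; no stereocentre.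

**Step 2**
Reactants: 3 benzyl 12-bromododecyl ether; 4 ethyl 2,2-diethoxyacetate
Product: 6 14-(benzyloxy)-1,1-diethoxytetradecan-2-one, via Grignard reagent 5 (not isolated)
Conditions: Mg, I2 (cat.), THF, 50 °C; then addition to 4 (1.5 equiv), THF, −78 °C; cold 1 M HCl quench
Reagents that add atoms: ethyl 2,2-diethoxyacetate, CCOC(=O)C(OCC)OCC
Why: Acylation of a Grignard reagent by an α,α-dialkoxy ester should stop at the ketone because the chelated tetrahedral magnesium alkoxide survives at −78 °C until the quench; no stereocentre.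

**Step 3**
Reactants: 6 14-(benzyloxy)-1,1-diethoxytetradecan-2-one; 7 acetimidohydrazide hydrochloride (acetamidrazone hydrochloride)
Product: 9 5-[12-(benzyloxy)dodecyl]-3-methyl-1,2,4-triazine, via ketoaldehyde 8 (not isolated)
Conditions: 2 M HCl, THF, 45 °C; then 7, NaHCO3, EtOH/H2O, 0 °C to rt
Reagents that add atoms: acetimidohydrazide hydrochloride, CC(=N)NN.Cl
Why: Acetal hydrolysis followed by the double condensation of an amidrazone with a 1,2-dicarbonyl compound (1,2,4-triazine synthesis); the hydrazine NH2 should attack the more electrophilic aldehyde and the amidine nitrogen the ketone, which places the chain on C5; no stereocentre.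

**Step 4**
Reactants: 9 5-[12-(benzyloxy)dodecyl]-3-methyl-1,2,4-triazine; 10 benzyloxyacetaldehyde
Product: 14 3-(benzyloxy)-6-[12-(benzyloxy)dodecyl]-2-methylpyridine, via enamine 11 (not isolated), via bicyclic cycloadduct 12 (not isolated), via dihydropyridine 13 (not isolated)
Conditions: pyrrolidine (1.5 equiv), 4 Å molecular sieves, 1,4-dioxane, 100 °C (sealed tube)
Reagents that add atoms: benzyloxyacetaldehyde, O=CCOCc1ccccc1
Why: Pyrrolidine condenses with 10 to the electron-rich 2-alkoxy enamine 11, which adds across C3 and C6 of the electron-poor triazine 9 in an inverse-electron-demand [4+2] cycloaddition; the triazine unit C3=N4–C5=C6 is the 2-azadiene that becomes C2=N1–C6=C5 of the piperidine, and the two new bonds are C2–C3 and C4–C5 (piperidine numbering). The closest known reaction is the Boger pyridine synthesis from 1,2,4-triazines and enamines. The six-membered ring is closed by this concerted, asynchronous cycloaddition to the bridged bicycle 12, whose temporary N=N bridge is then lost as dinitrogen by retro-[4+2] cleavage to give dihydropyridine 13, and elimination of pyrrolidine aromatises 13 to 14. The stereocentres of 12 and 13 are transient and vanish on aromatisation, so this step needs no stereocontrol; the three ring stereocentres are set in step 5. The selectivity needed is regiochemical: the nucleophilic enamine β-carbon, which carries the benzyloxy group, should bond to triazine C3 (flanked by two nitrogens, the most electrophilic carbon), which puts the oxygen next to the methyl-bearing carbon, and the acidic C3–H of 13 (α to C=N) should expel the amine on C4 and not benzyl alcohol.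

**Step 5**
Reactants: 14 3-(benzyloxy)-6-[12-(benzyloxy)dodecyl]-2-methylpyridine
Product: 16 rac-(2S,3S,6R)-6-(12-hydroxydodecyl)-2-methylpiperidin-3-ol, via pyridinol 15 (not isolated)
Conditions: H2 (1 atm), Pd/C (10%), AcOH, rt; then Rh/Al2O3 (5%), H2 (5 bar), AcOH, 50 °C; aq NaOH work-up
Reagents that add atoms: none
Why: Hydrogenolysis of both benzyl ethers over Pd, then heterogeneous hydrogenation of the pyridinium ring over Rh, in which all hydrogens are delivered to the face lying on the metal (cis addition), should set C2, C3 and C6 all-cis in racemic form.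

**Step 6**
Reactants: 16 rac-(2S,3S,6R)-6-(12-hydroxydodecyl)-2-methylpiperidin-3-ol
Product: 17 (2S,3S,6R)-6-(12-hydroxydodecyl)-2-methylpiperidin-3-ol
Conditions: O,O'-di-p-toluoyltartaric acid (1.0 equiv, one antipode), EtOH, recrystallisation to constant rotation; then 2 M NaOH, CH2Cl2
Reagents that add atoms: none
Why: Classical resolution by fractional crystallisation of diastereomeric ammonium salts, which differ in solubility, followed by liberation of the (2S,3S,6R) amine with base; which antipode of the acid gives the less soluble salt of the wanted amine has to be found by trial, and the step is written for that one.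

**Step 7**
Reactants: 17 (2S,3S,6R)-6-(12-hydroxydodecyl)-2-methylpiperidin-3-ol; 18 di-tert-butyl dicarbonate
Product: 19 tert-butyl (2S,3S,6R)-3-hydroxy-6-(12-hydroxydodecyl)-2-methylpiperidine-1-carboxylate
Conditions: Boc2O (1.5 equiv), Et3N, MeOH, 50 °C
Reagents that add atoms: di-tert-butyl dicarbonate, CC(C)(C)OC(=O)OC(=O)OC(C)(C)C
Why: Carbamate formation (Boc protection) at the secondary amine should be faster than carbonate formation at either hydroxyl in the absence of an acyl-transfer catalyst; stereocentres untouched.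

**Step 8**
Reactants: 19 tert-butyl (2S,3S,6R)-3-hydroxy-6-(12-hydroxydodecyl)-2-methylpiperidine-1-carboxylate
Product: 20 tert-butyl (2S,3S,6R)-3-hydroxy-2-methyl-6-(12-oxododecyl)piperidine-1-carboxylate
Conditions: TEMPO (0.1 equiv), PhI(OAc)2 (1.1 equiv), CH2Cl2, rt
Reagents that add atoms: none
Why: The oxoammonium-mediated TEMPO/PhI(OAc)2 oxidation is selective for the unhindered primary alcohol over the ring secondary alcohol and stops at the aldehyde; stereocentres untouched.

**Step 9**
Reactants: 20 tert-butyl (2S,3S,6R)-3-hydroxy-2-methyl-6-(12-oxododecyl)piperidine-1-carboxylate (two molecules)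
Product: 21 tert-butyl (2S,3S,6R)-6-[(12E)-23-[(2R,5S,6S)-1-(tert-butoxycarbonyl)-5-hydroxy-6-methylpiperidin-2-yl]-13-formyltricos-12-en-1-yl]-3-hydroxy-2-methylpiperidine-1-carboxylate
Conditions: pyrrolidine (0.2 equiv), PhCO2H (0.2 equiv), toluene, 40 °C
Reagents that add atoms: none
Why: Amine-catalysed self-aldol condensation (the enamine of one aldehyde adds to the iminium ion of a second, then the amine is eliminated); the only enolisable position is the aldehyde α-carbon, and the trisubstituted enal should form as the more stable E isomer with the chain trans to the formyl group; the ring stereocentres are remote and untouched.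

**Step 10**
Reactants: 21 the N,N'-di-Boc enal of step 9
Product: 22 (2E)-2-{10-[(2R,5S,6S)-5-hydroxy-6-methylpiperidin-2-yl]decyl}-14-[(2R,5S,6S)-5-hydroxy-6-methylpiperidin-2-yl]tetradec-2-enal (CNP0177491.1)
Conditions: TFA/CH2Cl2 (1:4), 0 °C; then aq NaHCO3
Reagents that add atoms: none
Why: Acidolysis of both tert-butyl carbamates (loss of 2-methylpropene and CO2) and neutralisation should give the free diamine; the enal and the stereocentres should not be affected by cold TFA.

**Compound list**

1 | 12-bromododecan-1-ol | OCCCCCCCCCCCCBr | starting material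
2 | benzyl 2,2,2-trichloroacetimidate | ClC(Cl)(Cl)C(=N)OCc1ccccc1 | starting material
3 | benzyl 12-bromododecyl ether | BrCCCCCCCCCCCCOCc1ccccc1 | intermediate
4 | ethyl 2,2-diethoxyacetate | CCOC(=O)C(OCC)OCC | starting material
5 | [12-(benzyloxy)dodecyl]magnesium bromide (Grignard reagent, not isolated) | Br[Mg]CCCCCCCCCCCCOCc1ccccc1 | intermediate
6 | 14-(benzyloxy)-1,1-diethoxytetradecan-2-one | CCOC(OCC)C(=O)CCCCCCCCCCCCOCc1ccccc1 | intermediate
7 | acetimidohydrazide hydrochloride | CC(=N)NN.Cl | starting material
8 | 14-(benzyloxy)-2-oxotetradecanal (ketoaldehyde, not isolated) | O=CC(=O)CCCCCCCCCCCCOCc1ccccc1 | intermediate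
9 | 5-[12-(benzyloxy)dodecyl]-3-methyl-1,2,4-triazine | Cc1nncc(CCCCCCCCCCCCOCc2ccccc2)n1 | intermediate
10 | benzyloxyacetaldehyde | O=CCOCc1ccccc1 | starting material
11 | 1-[(E)-2-(benzyloxy)ethenyl]pyrrolidine (enamine, not isolated) | C1CCN(C1)/C=C/OCc1ccccc1 | intermediate
12 | 8-(benzyloxy)-6-[12-(benzyloxy)dodecyl]-4-methyl-7-(pyrrolidin-1-yl)-2,3,5-triazabicyclo[2.2.2]octa-2,5-diene (bicyclic cycloadduct, transient stereoisomer mixture, not isolated) | CC12N=NC(C(CCCCCCCCCCCCOCc3ccccc3)=N1)C(N1CCCC1)C2OCc1ccccc1 | intermediate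
13 | 3-(benzyloxy)-6-[12-(benzyloxy)dodecyl]-2-methyl-4-(pyrrolidin-1-yl)-3,4-dihydropyridine (transient stereoisomer mixture, not isolated) | CC1=NC(CCCCCCCCCCCCOCc2ccccc2)=CC(N2CCCC2)C1OCc1ccccc1 | intermediate
14 | 3-(benzyloxy)-6-[12-(benzyloxy)dodecyl]-2-methylpyridine | Cc1nc(CCCCCCCCCCCCOCc2ccccc2)ccc1OCc1ccccc1 | intermediate
15 | 6-(12-hydroxydodecyl)-2-methylpyridin-3-ol (pyridinol, not isolated) | Cc1nc(CCCCCCCCCCCCO)ccc1O | intermediate
16 | rac-(2S,3S,6R)-6-(12-hydroxydodecyl)-2-methylpiperidin-3-ol (all-cis racemate) | C[C@@H]1N[C@H](CCCCCCCCCCCCO)CC[C@@H]1O.C[C@H]1N[C@@H](CCCCCCCCCCCCO)CC[C@H]1O | intermediate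
17 | (2S,3S,6R)-6-(12-hydroxydodecyl)-2-methylpiperidin-3-ol | C[C@@H]1N[C@H](CCCCCCCCCCCCO)CC[C@@H]1O | intermediate
18 | di-tert-butyl dicarbonate | CC(C)(C)OC(=O)OC(=O)OC(C)(C)C | starting material
19 | tert-butyl (2S,3S,6R)-3-hydroxy-6-(12-hydroxydodecyl)-2-methylpiperidine-1-carboxylate | C[C@@H]1N(C(=O)OC(C)(C)C)[C@H](CCCCCCCCCCCCO)CC[C@@H]1O | intermediate
20 | tert-butyl (2S,3S,6R)-3-hydroxy-2-methyl-6-(12-oxododecyl)piperidine-1-carboxylate | C[C@@H]1N(C(=O)OC(C)(C)C)[C@H](CCCCCCCCCCCC=O)CC[C@@H]1O | intermediate
21 | tert-butyl (2S,3S,6R)-6-[(12E)-23-[(2R,5S,6S)-1-(tert-butoxycarbonyl)-5-hydroxy-6-methylpiperidin-2-yl]-13-formyltricos-12-en-1-yl]-3-hydroxy-2-methylpiperidine-1-carboxylate | C[C@@H]1N(C(=O)OC(C)(C)C)[C@H](CCCCCCCCCCC/C=C(/C=O)CCCCCCCCCC[C@@H]2CC[C@H](O)[C@H](C)N2C(=O)OC(C)(C)C)CC[C@@H]1O | intermediate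
22 | (2E)-2-{10-[(2R,5S,6S)-5-hydroxy-6-methylpiperidin-2-yl]decyl}-14-[(2R,5S,6S)-5-hydroxy-6-methylpiperidin-2-yl]tetradec-2-enal | C[C@@H]1N[C@H](CCCCCCCCCCC/C=C(/C=O)CCCCCCCCCC[C@@H]2CC[C@H](O)[C@H](C)N2)CC[C@@H]1O | target

**Total step count:** 10 steps.
**Longest linear sequence:** 10 steps (from 1).

**Steps most likely to fail**

Step 4 (key cycloaddition). The dialkyl-substituted triazine may react too slowly with the enamine, the cycloaddition may take the opposite orientation, or aromatisation may proceed by loss of benzyl alcohol instead of pyrrolidine. The fallback builds the pyridine by the known ring transformation of a 2-acylfuran with ammonia. It sets out from bromide 3: alkylation of 2-furyllithium (furan, n-BuLi, THF, then 3) should give 2-[12-(benzyloxy)dodecyl]furan F1. Friedel–Crafts acetylation at the free α-position (Ac2O, BF3·OEt2, CH2Cl2, 0 °C) should give 1-{5-[12-(benzyloxy)dodecyl]furan-2-yl}ethan-1-one F2. Heating with aqueous NH3/NH4Cl (170 °C, autoclave) should give 6-[12-(benzyloxy)dodecyl]-2-methylpyridin-3-ol F3. Under the conditions of step 5, F3 should lose its benzyl group to pyridinol 15 and be hydrogenated, so the fallback comes back to the route at 16.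

Step 6 (resolution). Salt formation may give waxy, non-crystalline salts because of the long chain, or crystallisation may proceed without useful enrichment. The fallback sets out from racemate 16, which is N-protected under the conditions of step 7 to rac-tert-butyl (2S,3S,6R)-3-hydroxy-6-(12-hydroxydodecyl)-2-methylpiperidine-1-carboxylate F4. The enantiomers of F4 are then separated by preparative chromatography on a chiral stationary phase (amylose tris(3,5-dimethylphenylcarbamate), supercritical CO2/MeOH). The (2S,3S,6R) fraction is 19, where the fallback comes back to the route.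

Step 9 (dimerisation). The self-condensation may stall at partial conversion, or the enal may react further through its dienamine to oligomers. The fallback joins the two halves by olefin cross-metathesis and sets out from aldehyde 20. One portion is α-methylenated (aqueous formaldehyde, pyrrolidine/propionic acid, i-PrOH, 45 °C) to tert-butyl (2S,3S,6R)-6-(11-formyldodec-11-en-1-yl)-3-hydroxy-2-methylpiperidine-1-carboxylate F5. A second portion is methylenated by a Wittig reaction (Ph3P=CH2, THF, 0 °C) to tert-butyl (2S,3S,6R)-3-hydroxy-2-methyl-6-(tridec-12-en-1-yl)piperidine-1-carboxylate F6. Cross-metathesis of F5 and F6 (second-generation Hoveyda–Grubbs catalyst, CH2Cl2, 40 °C) should give the E-trisubstituted enal 21, where the fallback comes back to the route.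

**Further compounds**

F1 | step 4 | 2-[12-(benzyloxy)dodecyl]furan | c1coc(CCCCCCCCCCCCOCc2ccccc2)c1
F2 | step 4 | 1-{5-[12-(benzyloxy)dodecyl]furan-2-yl}ethan-1-one | CC(=O)c1ccc(CCCCCCCCCCCCOCc2ccccc2)o1
F3 | step 4 | 6-[12-(benzyloxy)dodecyl]-2-methylpyridin-3-ol | Cc1nc(CCCCCCCCCCCCOCc2ccccc2)ccc1O
F4 | step 6 | rac-tert-butyl (2S,3S,6R)-3-hydroxy-6-(12-hydroxydodecyl)-2-methylpiperidine-1-carboxylate | C[C@@H]1N(C(=O)OC(C)(C)C)[C@H](CCCCCCCCCCCCO)CC[C@@H]1O.C[C@H]1N(C(=O)OC(C)(C)C)[C@@H](CCCCCCCCCCCCO)CC[C@H]1O
F5 | step 9 | tert-butyl (2S,3S,6R)-6-(11-formyldodec-11-en-1-yl)-3-hydroxy-2-methylpiperidine-1-carboxylate | C[C@@H]1N(C(=O)OC(C)(C)C)[C@H](CCCCCCCCCCC(=C)C=O)CC[C@@H]1O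
F6 | step 9 | tert-butyl (2S,3S,6R)-3-hydroxy-2-methyl-6-(tridec-12-en-1-yl)piperidine-1-carboxylate | C[C@@H]1N(C(=O)OC(C)(C)C)[C@H](CCCCCCCCCCCC=C)CC[C@@H]1O
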